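Ring D is grown on the phenolic oxygen of a finished A–B–C trimer rather than coupled to it. In ring D the ether oxygen on C1 lies para to the C4 hydroxyl, C3 and C5 are oxygenated, and C2 and C6 bear hydrogen. This is the 4-alkoxyphenol pattern typical of a chromium carbene benzannulation. In one operation a carbene complex, ethoxyacetylene and one carbonyl ligand form C1–C2, C3–C4 and C4–C5 and close the ring, so the most crowded diaryl ether is never made by a coupling reaction. The precursor is a Cr(CO)5 carbene whose carbon bears the heptamethylated A–B–C aryloxy group and a (Z)-2-ethoxyvinyl arm.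

Key step: step 7

Remark: retentive bromine–lithium exchange is taken to deliver the Z-ethoxyvinyl arm. Partial Z/E drift of this push–pull alkene in the carbene complexes would be harmless, because C5 ends as an aromatic carbon.

Step 1
Reactants: 1 2,4,6-trimethoxyphenol; 2 4-fluoro-2,6-dimethoxybenzaldehyde
Product: 3 2,6-dimethoxy-4-(2,4,6-trimethoxyphenoxy)benzaldehyde (A–B aldehyde)
Conditions: K2CO3, DMSO, 110 °C, Ar
Reagents that add atoms: none
Why: Nucleophilic aromatic substitution by addition–elimination: the para formyl group stabilises the Meisenheimer adduct, fluoride is the best leaving group on the ring, and the methoxy groups meta to the C–F carbon do not work against attack by the hindered but electron-rich phenoxide of 1.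

Step 2
Reactants: 3 A–B aldehyde
Product: 5 2,6-dimethoxy-4-(2,4,6-trimethoxyphenoxy)phenol (A–B phenol), via A–B aryl formate 4 (not isolated)
Conditions: mCPBA (1.1 equiv), CH2Cl2, 0 °C → rt; crude formate, K2CO3 (cat.), MeOH, rt
Reagents that add atoms: 3-chloroperbenzoic acid (mCPBA) O=C(OO)c1cccc(Cl)c1
Why: Baeyer–Villiger oxidation used in the Dakin sense: because 3 has no free ortho or para hydroxyl a peracid replaces alkaline H2O2, the very electron-rich aryl group migrates in preference to hydride, and formate 4 masks the new phenol from over-oxidation until catalytic methanolysis frees it.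

Step 3
Reactants: 5 A–B phenol; 2 4-fluoro-2,6-dimethoxybenzaldehyde
Product: 6 4-[2,6-dimethoxy-4-(2,4,6-trimethoxyphenoxy)phenoxy]-2,6-dimethoxybenzaldehyde (A–B–C aldehyde)
Conditions: K2CO3, DMSO, 120 °C, Ar
Reagents that add atoms: none
Why: The same SNAr addition–elimination as in step 1, now with the 2,6-dimethoxyphenoxide of 5, whose steric demand at oxygen equals that of 1, so that the aldehyde again activates only the C–F carbon.

Step 4
Reactants: 6 A–B–C aldehyde
Product: 8 4-[2,6-dimethoxy-4-(2,4,6-trimethoxyphenoxy)phenoxy]-2,6-dimethoxyphenol (A–B–C phenol), via A–B–C aryl formate 7 (not isolated)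
Conditions: mCPBA (1.1 equiv), CH2Cl2, 0 °C → rt; crude formate, K2CO3 (cat.), MeOH, rt
Reagents that add atoms: 3-chloroperbenzoic acid (mCPBA) O=C(OO)c1cccc(Cl)c1
Why: Second Baeyer–Villiger/Dakin-type sequence, in which only ring C carries the formyl group, aryl migration is again favoured by two ortho methoxy groups and a para aryloxy group, and the ethers of rings A and B are inert to one equivalent of peracid at or below room temperature.

Step 5
Reactants: 9 (Z)-1-bromo-2-ethoxyethene; 10 hexacarbonylchromium
Product: 13 tetramethylammonium pentacarbonyl[(Z)-3-ethoxy-1-oxidoprop-2-en-1-ylidene]chromate, via (Z)-2-ethoxyvinyllithium 11 (not isolated), via Li[(CO)5CrC(O)CH=CHOEt] 12 (not isolated)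
Conditions: t-BuLi (2 equiv), Et2O, −78 °C; Cr(CO)6, THF, −78 → 0 °C; then Me4NBr, degassed H2O, 0 °C
Reagents that add atoms: tetramethylammonium bromide C[N+](C)(C)C.[Br-]; tert-butyllithium [Li]C(C)(C)C (lithium, present only in 11 and 12)
Why: Bromine–lithium exchange with retention gives 11, which resists loss of LiOEt because lithium and ethoxy are syn on the double bond, and its addition to a carbonyl ligand of Cr(CO)6 is the first half of the Fischer carbene synthesis, while cation exchange turns 12 into a storable salt that dissolves in CH2Cl2.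

Step 6
Reactants: 13 tetramethylammonium acylchromate (1.3 equiv); 8 A–B–C phenol
Product: 15 pentacarbonyl{[4-[2,6-dimethoxy-4-(2,4,6-trimethoxyphenoxy)phenoxy]-2,6-dimethoxyphenoxy][(Z)-2-ethoxyvinyl]carbene}chromium, via (CO)5Cr=C(OAc)CH=CHOEt 14 (not isolated)
Conditions: AcBr, CH2Cl2, −40 °C; then 8, iPr2NEt, −40 → 0 °C, Ar
Reagents that add atoms: acetyl bromide CC(=O)Br (acetyl group, present only in 14)
Why: O-Acylation of 13 gives the strongly electrophilic acyloxycarbene complex 14, and addition–elimination of a phenol at its carbene carbon with loss of acetate is the established entry to aryloxy Fischer carbene complexes, the carbene carbon being far more electrophilic than the ethoxy-deactivated C-β position.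

Step 7
Reactants: 15 aryloxy(2-ethoxyvinyl)carbene complex; 16 ethoxyacetylene
Product: 20 4-{4-[2,6-dimethoxy-4-(2,4,6-trimethoxyphenoxy)phenoxy]-2,6-dimethoxyphenoxy}-2,6-diethoxyphenol, via vinylcarbene complex (CO)4Cr=C(OEt)CH=C(OAr)CH=CHOEt 17 (not isolated), via dienylketene Cr(CO)3 complex 18 (not isolated), via ring D arene Cr(CO)3 complex 19 (not isolated)
Conditions: 16 (3 equiv, solution in hexanes), PhMe (0.4 M), 55 °C, sealed tube, Ar; then air, Et2O, daylight, rt
Reagents that add atoms: none
Why: Proposed new method: thermal loss of one cis carbonyl from 15, helped by the weakly donating aryloxy group and by the Z-ethoxy oxygen that can guard the free site as a hemilabile five-membered chelate, lets 16 bind and insert with its CH terminus joining the carbene carbon (C1–C2) to give the E-configured vinylcarbene 17, and migration of a carbonyl ligand onto the new ethoxy-bearing carbene carbon (C3–C4) gives the dienylketene complex 18. Ring D, the only ring formed, closes by a thermal 6π electrocyclisation in which the ketene carbon C4 bonds to the ethoxy-bearing vinyl carbon C5, and a proton shift from C5 to oxygen aromatises the ring to the phenol complex 19, from which air strips the Cr(CO)3 group. The closest known reaction is the Dötz benzannulation of alkenyl(aryloxy)carbene complexes of Cr(CO)5 with alkynes, an established diaryl ether synthesis, whereas the pairing of a 2-alkoxyvinyl arm with an ynol ether is untested. One regiochemical outcome is required, the ethoxy-bearing alkyne carbon next to C4, and both controls agree, since steric control in this reaction class puts the bulkier alkyne terminus beside the carbonyl-derived carbon and the nucleophilic CH end of the ynol ether matches the electrophilic carbene carbon. Carbonyl insertion must also outrun five-membered ring closure and arrest at the donor-stabilised stage 17, which the electron-poor aryloxy-substituted metal centre, a non-coordinating solvent and a high alkyne concentration all favour, and a pentacarbonyl form of 17, should it build up, belongs to the dienylcarbene class known to carbonylate and cyclise to ortho-alkoxyphenols under irradiation. No stereocentre is created, and the geometry of the ethoxyvinyl arm is erased when C5 becomes aromatic.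

Step 8
Reactants: 20 tetramer with ring D as 3,5-diethyl ether and free C4 hydroxyl
Product: 21 5-{2,6-dihydroxy-4-[2,6-dihydroxy-4-(2,4,6-trihydroxyphenoxy)phenoxy]phenoxy}benzene-1,2,3-triol (CNP0333502.0)
Conditions: BBr3 (15 equiv), CH2Cl2, −78 °C → rt, Ar; then ice-water
Reagents that add atoms: none
Why: Lewis-acid ether cleavage: BBr3 coordinates each alkyl aryl ether oxygen and bromide removes methyl or ethyl by SN2, the ethyl groups being helped by the adjacent C4 borate, while the three diaryl ether links offer no sp3 carbon and stay intact.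

Compound list (π-bound Cr(CO)3 fragments are written as a separate SMILES component)
1 | 2,4,6-trimethoxyphenol | COc1cc(OC)c(O)c(OC)c1 | starting material
2 | 4-fluoro-2,6-dimethoxybenzaldehyde | COc1cc(F)cc(OC)c1C=O | starting material
3 | 2,6-dimethoxy-4-(2,4,6-trimethoxyphenoxy)benzaldehyde | COc1cc(OC)c(Oc2cc(OC)c(C=O)c(OC)c2)c(OC)c1 | intermediate
4 | 2,6-dimethoxy-4-(2,4,6-trimethoxyphenoxy)phenyl formate | COc1cc(OC)c(Oc2cc(OC)c(OC=O)c(OC)c2)c(OC)c1 | intermediate
5 | 2,6-dimethoxy-4-(2,4,6-trimethoxyphenoxy)phenol | COc1cc(OC)c(Oc2cc(OC)c(O)c(OC)c2)c(OC)c1 | intermediate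
6 | 4-[2,6-dimethoxy-4-(2,4,6-trimethoxyphenoxy)phenoxy]-2,6-dimethoxybenzaldehyde | COc1cc(OC)c(Oc2cc(OC)c(Oc3cc(OC)c(C=O)c(OC)c3)c(OC)c2)c(OC)c1 | intermediate
7 | 4-[2,6-dimethoxy-4-(2,4,6-trimethoxyphenoxy)phenoxy]-2,6-dimethoxyphenyl formate | COc1cc(OC)c(Oc2cc(OC)c(Oc3cc(OC)c(OC=O)c(OC)c3)c(OC)c2)c(OC)c1 | intermediate
8 | 4-[2,6-dimethoxy-4-(2,4,6-trimethoxyphenoxy)phenoxy]-2,6-dimethoxyphenol | COc1cc(OC)c(Oc2cc(OC)c(Oc3cc(OC)c(O)c(OC)c3)c(OC)c2)c(OC)c1 | intermediate
9 | (Z)-1-bromo-2-ethoxyethene | CCO/C=C\Br | starting material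
10 | hexacarbonylchromium | O=C=[Cr](=C=O)(=C=O)(=C=O)(=C=O)=C=O | starting material
11 | (Z)-2-ethoxyvinyllithium | CCO/C=C\[Li] | intermediate
12 | lithium pentacarbonyl[(Z)-3-ethoxy-1-oxidoprop-2-en-1-ylidene]chromate | CCO/C=C\C([O-])=[Cr](=C=O)(=C=O)(=C=O)(=C=O)=C=O.[Li+] | intermediate
13 | tetramethylammonium pentacarbonyl[(Z)-3-ethoxy-1-oxidoprop-2-en-1-ylidene]chromate | CCO/C=C\C([O-])=[Cr](=C=O)(=C=O)(=C=O)(=C=O)=C=O.C[N+](C)(C)C | intermediate
14 | pentacarbonyl[acetoxy((Z)-2-ethoxyvinyl)carbene]chromium | CCO/C=C\C(OC(C)=O)=[Cr](=C=O)(=C=O)(=C=O)(=C=O)=C=O | intermediate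
15 | pentacarbonyl[(A–B–C aryloxy)((Z)-2-ethoxyvinyl)carbene]chromium | CCO/C=C\C(Oc1c(OC)cc(Oc2c(OC)cc(Oc3c(OC)cc(OC)cc3OC)cc2OC)cc1OC)=[Cr](=C=O)(=C=O)(=C=O)(=C=O)=C=O | intermediate
16 | ethoxyacetylene | C#COCC | starting material
17 | tetracarbonyl[(2E,4Z)-3-(A–B–C aryloxy)-1,5-diethoxypenta-2,4-dien-1-ylidene]chromium | CCO/C=C\C(Oc1c(OC)cc(Oc2c(OC)cc(Oc3c(OC)cc(OC)cc3OC)cc2OC)cc1OC)=C/C(OCC)=[Cr](=C=O)(=C=O)(=C=O)=C=O | intermediate
18 | tricarbonylchromium complex of (3E,5Z)-4-(A–B–C aryloxy)-2,6-diethoxyhexa-1,3,5-trien-1-one | CCO/C=C\C(Oc1c(OC)cc(Oc2c(OC)cc(Oc3c(OC)cc(OC)cc3OC)cc2OC)cc1OC)=C/C(OCC)=C=O.[Cr](=C=O)(=C=O)=C=O | intermediate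
19 | tricarbonyl(η6-ring D)chromium complex of 20 | CCOc1cc(Oc2c(OC)cc(Oc3c(OC)cc(Oc4c(OC)cc(OC)cc4OC)cc3OC)cc2OC)cc(OCC)c1O.[Cr](=C=O)(=C=O)=C=O | intermediate
20 | 4-{4-[2,6-dimethoxy-4-(2,4,6-trimethoxyphenoxy)phenoxy]-2,6-dimethoxyphenoxy}-2,6-diethoxyphenol | CCOc1cc(Oc2c(OC)cc(Oc3c(OC)cc(Oc4c(OC)cc(OC)cc4OC)cc3OC)cc2OC)cc(OCC)c1O | intermediate
21 | 5-{2,6-dihydroxy-4-[2,6-dihydroxy-4-(2,4,6-trihydroxyphenoxy)phenoxy]phenoxy}benzene-1,2,3-triol | Oc1cc(O)c(Oc2cc(O)c(Oc3cc(O)c(Oc4cc(O)c(O)c(O)c4)c(O)c3)c(O)c2)c(O)c1 | target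

Total step count: 8. Longest linear sequence: 7 (steps 1–4, 6, 7 and 8). Step 5 is a one-step side branch.

Steps most likely to fail

1. **Step 7.**
   - What may go wrong: the sequence may stop after alkyne insertion, because the new carbene carbon is stabilised by its ethoxy group and the chain by two further donors. Ring closure without carbonyl uptake and oligomerisation of the ynol ether on the metal may also compete.
   - Fallback: it sets out from 8 and uses only chemistry already run twice in the route. A third fluoride displacement on 2 (K2CO3, DMSO, 120 °C) should give the A–B–C–D aldehyde F1. mCPBA in CH2Cl2 should convert it into the A–B–C–D aryl formate F2. Catalytic methanolysis should then free the nonamethyl tetramer phenol F3. BBr3 in CH2Cl2 cleaves its nine methyl ethers, and the route is rejoined at 21.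

2. **Step 6.**
   - What may go wrong: attack of the doubly ortho-substituted phenol at the carbene carbon may be slower than thermal decay of the acyloxycarbene complex. Conjugate attack at C-β with loss of ethanol may also intervene.
   - Fallback: it sets out from 8 and makes the last ether by an Ullmann-type coupling with commercial 5-iodo-1,2,3-trimethoxybenzene (Ic1cc(OC)c(OC)c(OC)c1). The conditions are CuI (cat.), picolinic acid, K3PO4, DMSO, 90 °C, a system suited to hindered phenols. This should give the decamethyl ether of the target F4. BBr3 in CH2Cl2 then removes all ten methyl groups, and the route is rejoined at 21.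

3. **Step 8.**
   - What may go wrong: dealkylation may be incomplete across nine sites, and the free decaphenol may oxidise in air during purification.
   - Fallback: it sets out from 20 and replaces direct isolation by a derivatise–purify–release sequence. The crude BBr3 product is acetylated at once (Ac2O, pyridine, rt) to the air-stable decaacetate of the target F5. This compound can be separated from partly alkylated material by ordinary chromatography on silica. Acid-catalysed methanolysis (cat. HCl, MeOH, Ar, rt) gives only volatile by-products, and the route is rejoined at 21.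

Further compounds
F1 | step 7 | 4-{4-[2,6-dimethoxy-4-(2,4,6-trimethoxyphenoxy)phenoxy]-2,6-dimethoxyphenoxy}-2,6-dimethoxybenzaldehyde | COc1cc(OC)c(Oc2cc(OC)c(Oc3cc(OC)c(Oc4cc(OC)c(C=O)c(OC)c4)c(OC)c3)c(OC)c2)c(OC)c1
F2 | step 7 | 4-{4-[2,6-dimethoxy-4-(2,4,6-trimethoxyphenoxy)phenoxy]-2,6-dimethoxyphenoxy}-2,6-dimethoxyphenyl formate | COc1cc(OC)c(Oc2cc(OC)c(Oc3cc(OC)c(Oc4cc(OC)c(OC=O)c(OC)c4)c(OC)c3)c(OC)c2)c(OC)c1
F3 | step 7 | 4-{4-[2,6-dimethoxy-4-(2,4,6-trimethoxyphenoxy)phenoxy]-2,6-dimethoxyphenoxy}-2,6-dimethoxyphenol | COc1cc(OC)c(Oc2cc(OC)c(Oc3cc(OC)c(Oc4cc(OC)c(O)c(OC)c4)c(OC)c3)c(OC)c2)c(OC)c1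
F4 | step 6 | decamethyl ether of 21 | COc1cc(OC)c(Oc2cc(OC)c(Oc3cc(OC)c(Oc4cc(OC)c(OC)c(OC)c4)c(OC)c3)c(OC)c2)c(OC)c1
F5 | step 8 | decaacetate of 21 | CC(=O)Oc1cc(OC(C)=O)c(Oc2cc(OC(C)=O)c(Oc3cc(OC(C)=O)c(Oc4cc(OC(C)=O)c(OC(C)=O)c(OC(C)=O)c4)c(OC(C)=O)c3)c(OC(C)=O)c2)c(OC(C)=O)c1
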